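Numbering follows the target SMILES, with carbonyl and hydroxyl oxygens left out: C1–C3 propanoic acid, C4–C9 ring A, C10 lactone carbonyl, O11, C12, spiro C13, C14 ketone, C15, C16, O17, C18, C19, C20 (CMe2).
Retrosynthesis: the O17–C18 ether is cut to a C16/C18 diol; ring A is cut at C6–C7 and C8–C9 (Diels–Alder of a C7=C8 lactone with a 2-ethoxy diene carrying C1–C4, the C5 oxygen removed afterwards); the lactone is cut at O11–C10 back to two esters; ring C is cut at C13–C19 (Conia-ene); the chain is cut at C13–C7 (Michael) and C15–C16 (vinylogous aldol).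
Forward: acyclic keto ester chain, then ring C, then spiro lactone ring B, then ring A, the oxa bridge last, then the two oxidations.
Stereochemistry: C16 from the catalytic asymmetric aldol; C13 from C16 in the ring closure; C14 (temporary) and C19 by hydride and borane additions to the chair-locked ring C; C7 and C8 from the suprafacial cycloaddition on the face away from the axial C20 methyl; C4 by equilibration next to the C5 ketone; C2 from methyl (S)-3-hydroxy-2-methylpropanoate.

Key step: step 8

Assumption: the (S)-BINOL titanium catalyst of step 4 is taken to give the (S)-carbinol at C16; should the sense be the opposite, (R)-BINOL is used and nothing else changes.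

Step 1
Reactants: 1 2,2-dimethylbut-3-ynoic acid
Product: 2 2,2-dimethylbut-3-yn-1-ol
Conditions: LiAlH4, Et2O, 0 °C → rt
Reagents that add atoms: none
Why: Hydride reduction of the acid to the neopentyl alcohol is standard, and the terminal alkyne is only deprotonated and is recovered on work-up.

Step 2
Reactants: 2 2,2-dimethylbut-3-yn-1-ol
Product: 3 2,2-dimethylbut-3-ynal
Conditions: DMP, CH2Cl2, 0 °C → rt; the volatile aldehyde is kept as a CH2Cl2 solution
Reagents that add atoms: none
Why: Dess–Martin oxidation of a primary alcohol stops at the aldehyde, which has no α-hydrogen and can neither enolise nor self-condense.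

Step 3
Reactants: 4 2,2,6-trimethyl-4H-1,3-dioxin-4-one
Product: 5 dienol silane [(2,2-dimethyl-6-methylidene-6H-1,3-dioxin-4-yl)oxy]trimethylsilane
Conditions: LiN(iPr)2, THF, −78 °C; then TMSCl
Reagents that add atoms: chlorotrimethylsilane, C[Si](C)(C)Cl
Why: γ-Deprotonation of the vinylogous ester and O-silylation give the dienol silane, the usual nucleophile of vinylogous Mukaiyama aldol reactions.

Step 4
Reactants: 3 2,2-dimethylbut-3-ynal; 5 dienol silane
Product: 7 6-[(2S)-2-hydroxy-3,3-dimethylpent-4-yn-1-yl]-2,2-dimethyl-4H-1,3-dioxin-4-one, via trimethylsilyl ether 6 (not isolated)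
Conditions: Ti(OiPr)4/(S)-BINOL (20 mol%), 4 Å MS, THF, −78 → −20 °C; then 1 M HCl, THF, 0 °C
Reagents that add atoms: none
Why: The titanium BINOLate-catalysed vinylogous Mukaiyama aldol adds the γ-carbon of the dienol silane to one face of the non-enolisable aldehyde and so sets C16 (bond C15–C16), the silyl ether being cleaved on acidic work-up.

Step 5
Reactants: 7 hydroxy dioxinone
Product: 8 tert-butyldimethylsilyl ether of 7
Conditions: TBSOTf, 2,6-lutidine, CH2Cl2, −78 → 0 °C
Reagents that add atoms: tert-butyldimethylsilyl triflate, CC(C)(C)[Si](C)(C)OS(=O)(=O)C(F)(F)F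
Why: A silyl triflate with a hindered pyridine silylates even this neopentyl secondary alcohol, and capping the hydroxyl now prevents its lactonisation onto the acylketene of the next step.

Step 6
Reactants: 8 silyl ether dioxinone
Product: 10 methyl (5S)-5-[(tert-butyldimethylsilyl)oxy]-6,6-dimethyl-3-oxooct-7-ynoate, via acylketene 9 (not isolated)
Conditions: MeOH (10 equiv), toluene, 110 °C, sealed tube
Reagents that add atoms: methanol, CO
Why: Thermal retro-hetero-Diels–Alder loss of acetone gives an acylketene that methanol traps as the β-keto methyl ester.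

Step 7
Reactants: 10 β-keto ester; 11 tert-butyl acrylate
Product: 12 5-tert-butyl 1-methyl 2-[(3S)-3-[(tert-butyldimethylsilyl)oxy]-4,4-dimethylhex-5-ynoyl]pentanedioate (both C13 epimers)
Conditions: Cs2CO3 (10 mol%), MeCN, 0 °C → rt, 1.05 equiv of 11
Reagents that add atoms: none
Why: Michael addition of the doubly activated C13–H to the acrylate installs the C7–C8–C10 arm, the mild carbonate leaving the C15 position and the β-silyloxy group untouched; C13 stays epimerisable here and is not yet fixed.

Step 8
Reactants: 12 alkynyl β-keto ester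
Product: 13 methyl (1R,4S)-1-(3-tert-butoxy-3-oxopropyl)-4-[(tert-butyldimethylsilyl)oxy]-3,3-dimethyl-2-methylidene-6-oxocyclohexane-1-carboxylate
Conditions: [tBu2(o-biphenyl)P]AuNTf2 (5 mol%), CH2Cl2, 40 °C
Reagents that add atoms: none
Why: The cationic monovalent gold complex binds the terminal alkyne, the hydrogen-bonded Z-enol of the β-keto ester adds through C13 to the internal alkyne carbon C19 from the side opposite to gold, and protodeauration of the alkenylgold releases the exocyclic C19=C18 methylidene; the closest known reaction type is the Conia-ene cycloisomerisation of ω-alkynyl β-keto esters. Ring C closes in the 6-exo-dig mode with the enol double bond inside the forming ring, and C13 becomes quaternary. The C13 configuration is to come from the C16 silyloxy stereocenter through a chair-like transition state: the silyloxy group is placed equatorial, the ester, held in the enol plane by the hydrogen bond to the enol oxygen, ends equatorial and the propanoate arm axial, so that C12 is trans to the C16 oxygen. The step needs 6-exo instead of 7-endo closure and C- instead of O-attack; both follow from Markovnikov attack at the substituted alkyne carbon, and the gem-dimethyl group next to the alkyne helps the chain to fold. The face selectivity at C13 rests only on this 1,4-relationship and is the least secure point of the step.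

Step 9
Reactants: 13 ring C keto ester
Product: 14 C14 alcohol (OH cis to the C16 silyloxy group)
Conditions: NaBH4, MeOH, −20 °C
Reagents that add atoms: none
Why: Borohydride reduces only the ketone, which would not survive the borane, aluminium hydride and amide base used later; hydride enters on the face opposite to the propanoate arm of C13 and gives the C14 alcohol cis to the C16 oxygen, a center that is oxidised back in the last step.

Step 10
Reactants: 14 C14 alcohol
Product: 15 C14 benzyl ether
Conditions: 2-benzyloxy-1-methylpyridinium triflate, MgO, PhCF3, 83 °C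
Reagents that add atoms: 2-benzyloxy-1-methylpyridinium triflate, C[n+]1ccccc1OCc1ccccc1.[O-]S(=O)(=O)C(F)(F)F
Why: This neutral benzyl-transfer salt etherifies hindered alcohols without acid or base and so spares the silyl ether, both esters and the retro-aldol-prone β-hydroxy ester.

Step 11
Reactants: 15 C14 benzyl ether
Product: 17 C18 primary alcohol (C14 OBn and C16 OTBS and C19 CH2OH all cis), via primary alkylborane 16 (not isolated)
Conditions: BH3·THF, THF, 0 °C → rt; then H2O2, NaOH, 0 °C
Reagents that add atoms: hydrogen peroxide, OO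
Why: Anti-Markovnikov hydroboration–oxidation puts the oxygen on C18; the cis ether groups on C14 and C16 hold ring C in the chair with both equatorial, where one face of the methylidene is shielded by the axial propanoate arm and the axial C20 methyl, so hydrogen reaches C19 from the other face and C18 ends cis to the C16 oxygen.

Step 12
Reactants: 17 C18 primary alcohol
Product: 18 C18 tert-butyldimethylsilyl ether
Conditions: TBSCl, imidazole, DMF, 0 °C → rt
Reagents that add atoms: tert-butyldimethylsilyl chloride, CC(C)(C)[Si](C)(C)Cl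
Why: Routine silylation of the only free hydroxyl masks C18; the ether bridge is closed only after the cycloaddition so that ring C stays locked in one chair until then.

Step 13
Reactants: 18 bis-silyl ether diester
Product: 19 C10,C12-diol
Conditions: LiAlH4, THF, 0 °C → rt
Reagents that add atoms: none
Why: Aluminium hydride reduces the methyl and the tert-butyl ester to the C12 and C10 primary alcohols and leaves silyl and benzyl ethers alone.

Step 14
Reactants: 19 C10,C12-diol
Product: 21 spiro δ-lactone (C10 carbonyl), via C10 lactol 20 (not isolated)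
Conditions: TEMPO (20 mol%), PhI(OAc)2 (2.5 equiv), CH2Cl2, rt
Reagents that add atoms: none
Why: In this oxidative lactonisation of a 1,5-diol the nitroxyl catalyst attacks the unhindered C10 alcohol before the neopentyl C12 alcohol, the aldehyde closes to the lactol with the C12 hydroxyl and is oxidised on, so the carbonyl ends at C10.

Step 15
Reactants: 21 spiro δ-lactone
Product: 24 C7=C8 unsaturated spiro lactone, via C8 phenylselenide 22 (not isolated), via selenoxide 23 (not isolated)
Conditions: LiN(iPr)2, THF, −78 °C; PhSeBr; then H2O2, pyridine, CH2Cl2, 0 °C → rt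
Reagents that add atoms: none
Why: Selenenylation of the lactone enolate at C8 and syn-elimination of the selenoxide toward C7 is the standard dehydrogenation of lactones, and no other acidic C–H is present at this stage.

Step 16
Reactants: 25 methyl (2S)-3-hydroxy-2-methylpropanoate
Product: 26 methyl (2S)-3-(benzyloxy)-2-methylpropanoate
Conditions: benzyl 2,2,2-trichloroacetimidate, TfOH (cat.), CH2Cl2/cyclohexane, 0 °C → rt
Reagents that add atoms: benzyl 2,2,2-trichloroacetimidate, ClC(Cl)(Cl)C(=N)OCc1ccccc1
Why: Acid-catalysed benzylation with the imidate avoids base and therefore neither epimerises the α-stereocenter (the future C2) nor causes β-elimination.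

Step 17
Reactants: 26 benzyloxy ester
Product: 28 (3S)-4-(benzyloxy)-3-methylbutan-2-one, via N-methoxy-N-methylamide 27 (not isolated)
Conditions: MeNH(OMe)·HCl, iPrMgCl, THF, −20 °C; then MeMgBr, 0 °C
Reagents that add atoms: methylmagnesium bromide, C[Mg]Br
Why: The ester is converted in the flask to the N-methoxy-N-methylamide, whose magnesium chelate takes up a single methyl Grignard equivalent and gives the methyl ketone without epimerisation.

Step 18
Reactants: 28 methyl ketone
Product: 29 (3S)-4-(benzyloxy)-3-methylbut-1-en-2-yl trifluoromethanesulfonate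
Conditions: KN(SiMe3)2, THF, −78 °C; then PhNTf2
Reagents that add atoms: N-phenylbis(trifluoromethanesulfonimide), FC(F)(F)S(=O)(=O)N(c1ccccc1)S(=O)(=O)C(F)(F)F
Why: Kinetic deprotonation by the bulky amide occurs at the methyl group and not at the tertiary C2–H, and O-sulfonylation of that enolate gives the alkenyl triflate with C2 intact.

Step 19
Reactants: 29 alkenyl triflate; 30 tributyl(1-ethoxyvinyl)stannane
Product: 31 2-ethoxy diene ({[(2R)-4-ethoxy-2-methyl-3-methylidenepent-4-en-1-yl]oxy}methyl)benzene
Conditions: Pd(PPh3)4 (5 mol%), LiCl, THF, 65 °C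
Reagents that add atoms: none
Why: Stille coupling of an alkenyl triflate with an α-alkoxyvinylstannane, chloride assisting the transmetalation, is an established way to 2-alkoxy-1,3-dienes.

Step 20
Reactants: 24 unsaturated spiro lactone; 31 2-ethoxy diene
Product: 33 C5 ketone of the ring A–B–C tricycle, via cycloadduct enol ether 32 (not isolated)
Conditions: Me2AlCl (1.5 equiv), CH2Cl2, −40 → 0 °C; then 1 M HCl, THF, rt
Reagents that add atoms: water, O
Why: In this Lewis acid-promoted Diels–Alder reaction the ethoxy group directs C5 para to C8 (bonds C6–C7 and C8–C9), suprafacial addition makes the C7/C8 junction cis, and the diene adds to the face of C7=C8 that looks toward C14 and C15, because the three cis equatorial groups on C14, C16 and C19 hold ring C in the chair that puts C7 axial next to the axial C20 methyl and the C19 side chain; acid hydrolysis of the enol ether then gives the C5 ketone and lets C4 settle with its side chain equatorial, trans to C13.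

Step 21
Reactants: 33 C5 ketone
Product: 34 C5 tosylhydrazone
Conditions: TsNHNH2, EtOH, 50 °C
Reagents that add atoms: 4-methylbenzenesulfonohydrazide, Cc1ccc(cc1)S(=O)(=O)NN
Why: The unhindered cyclohexanone condenses with the sulfonyl hydrazide while the lactone is inert.

Step 22
Reactants: 34 C5 tosylhydrazone
Product: 36 C5 methylene compound, via tosylhydrazine 35 (not isolated)
Conditions: catecholborane, CHCl3, 0 °C; then NaOAc·3H2O, reflux
Reagents that add atoms: none
Why: Hydride transfer from catecholborane to the hydrazone and acetate-induced loss of sulfinate and nitrogen replace the C5 carbonyl by CH2 (a mild hydride variant of the Wolff–Kishner deoxygenation) without touching the lactone, C8 or C4.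

Step 23
Reactants: 36 C5 methylene compound
Product: 37 C16,C18-diol
Conditions: HF·pyridine, THF/pyridine, 0 → 40 °C
Reagents that add atoms: none
Why: Fluoride cleaves both silyl ethers and leaves the benzyl ethers and the lactone.

Step 24
Reactants: 37 C16,C18-diol
Product: 39 oxa-bridged C3,C14-dibenzyl ether, via C18 tosylate 38 (not isolated)
Conditions: TsCl, Et3N, DMAP (cat.), CH2Cl2, 0 °C; then NaH, THF, 0 °C → rt
Reagents that add atoms: none
Why: The primary C18 alcohol is sulfonylated selectively and the C16 alkoxide then displaces the tosylate in a 5-exo-tet Williamson closure with retention at C16, which is possible only because C18 and the C16 oxygen are cis; an alkoxide is used so that it outruns the neighbouring benzyl ether oxygen.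

Step 25
Reactants: 39 oxa-bridged dibenzyl ether
Product: 40 C3,C14-diol
Conditions: H2 (1 atm), Pd/C, EtOAc/EtOH, rt
Reagents that add atoms: none
Why: Hydrogenolysis removes both benzyl ethers under neutral conditions now that no alkene is left.

Step 26
Reactants: 40 C3,C14-diol
Product: 42 target CNP0152427.1, via keto aldehyde 41 (not isolated)
Conditions: CrO3, H2SO4, acetone/H2O, 0 °C
Reagents that add atoms: water, O
Why: Jones oxidation converts the C14 alcohol to the ketone and the primary alcohol through the aldehyde hydrate to the acid in one operation, the acidic medium avoiding β-elimination of the ether oxygen and epimerisation at C2.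

Compound list
1 | 2,2-dimethylbut-3-ynoic acid | CC(C)(C#C)C(=O)O | starting material
2 | 2,2-dimethylbut-3-yn-1-ol | CC(C)(C#C)CO | intermediate
3 | 2,2-dimethylbut-3-ynal | CC(C)(C#C)C=O | intermediate
4 | 2,2,6-trimethyl-4H-1,3-dioxin-4-one | CC1=CC(=O)OC(C)(C)O1 | starting material
5 | [(2,2-dimethyl-6-methylidene-6H-1,3-dioxin-4-yl)oxy]trimethylsilane | C=C1C=C(O[Si](C)(C)C)OC(C)(C)O1 | intermediate
6 | trimethylsilyl ether of 7 | CC1(C)OC(=O)C=C(C[C@H](O[Si](C)(C)C)C(C)(C)C#C)O1 | intermediate (not isolated)
7 | 6-[(2S)-2-hydroxy-3,3-dimethylpent-4-yn-1-yl]-2,2-dimethyl-4H-1,3-dioxin-4-one | CC1(C)OC(=O)C=C(C[C@H](O)C(C)(C)C#C)O1 | intermediate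
8 | 6-[(2S)-2-[(tert-butyldimethylsilyl)oxy]-3,3-dimethylpent-4-yn-1-yl]-2,2-dimethyl-4H-1,3-dioxin-4-one | CC1(C)OC(=O)C=C(C[C@H](O[Si](C)(C)C(C)(C)C)C(C)(C)C#C)O1 | intermediate
9 | acylketene from 8 | O=C=CC(=O)C[C@H](O[Si](C)(C)C(C)(C)C)C(C)(C)C#C | intermediate (not isolated)
10 | methyl (5S)-5-[(tert-butyldimethylsilyl)oxy]-6,6-dimethyl-3-oxooct-7-ynoate | COC(=O)CC(=O)C[C@H](O[Si](C)(C)C(C)(C)C)C(C)(C)C#C | intermediate
11 | tert-butyl acrylate | C=CC(=O)OC(C)(C)C | starting material
12 | 5-tert-butyl 1-methyl 2-[(3S)-3-[(tert-butyldimethylsilyl)oxy]-4,4-dimethylhex-5-ynoyl]pentanedioate, both C13 epimers | COC(=O)C(CCC(=O)OC(C)(C)C)C(=O)C[C@H](O[Si](C)(C)C(C)(C)C)C(C)(C)C#C | intermediate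
13 | methyl (1R,4S)-1-(3-tert-butoxy-3-oxopropyl)-4-[(tert-butyldimethylsilyl)oxy]-3,3-dimethyl-2-methylidene-6-oxocyclohexane-1-carboxylate | COC(=O)[C@@]1(CCC(=O)OC(C)(C)C)C(=O)C[C@H](O[Si](C)(C)C(C)(C)C)C(C)(C)C1=C | intermediate
14 | methyl (1R,4S,6R)-1-(3-tert-butoxy-3-oxopropyl)-4-[(tert-butyldimethylsilyl)oxy]-6-hydroxy-3,3-dimethyl-2-methylidenecyclohexane-1-carboxylate | COC(=O)[C@@]1(CCC(=O)OC(C)(C)C)[C@H](O)C[C@H](O[Si](C)(C)C(C)(C)C)C(C)(C)C1=C | intermediate
15 | C14 benzyl ether of 14 | COC(=O)[C@@]1(CCC(=O)OC(C)(C)C)[C@H](OCc2ccccc2)C[C@H](O[Si](C)(C)C(C)(C)C)C(C)(C)C1=C | intermediate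
16 | primary alkylborane from 15 (BH2 on C18, C18 cis to the C16 oxygen) | COC(=O)[C@@]1(CCC(=O)OC(C)(C)C)[C@H](OCc2ccccc2)C[C@H](O[Si](C)(C)C(C)(C)C)C(C)(C)[C@@H]1CB | intermediate (not isolated)
17 | C18 primary alcohol, C14 OBn, C16 OTBS and C19 CH2OH all cis and trans to the C12 ester | COC(=O)[C@@]1(CCC(=O)OC(C)(C)C)[C@H](OCc2ccccc2)C[C@H](O[Si](C)(C)C(C)(C)C)C(C)(C)[C@@H]1CO | intermediate
18 | C18 tert-butyldimethylsilyl ether of 17 | COC(=O)[C@@]1(CCC(=O)OC(C)(C)C)[C@H](OCc2ccccc2)C[C@H](O[Si](C)(C)C(C)(C)C)C(C)(C)[C@@H]1CO[Si](C)(C)C(C)(C)C | intermediate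
19 | C10,C12-diol from 18 | OC[C@@]1(CCCO)[C@H](OCc2ccccc2)C[C@H](O[Si](C)(C)C(C)(C)C)C(C)(C)[C@@H]1CO[Si](C)(C)C(C)(C)C | intermediate
20 | C10 lactol (C10 epimers) | OC1CC[C@]2(CO1)[C@H](OCc1ccccc1)C[C@H](O[Si](C)(C)C(C)(C)C)C(C)(C)[C@@H]2CO[Si](C)(C)C(C)(C)C | intermediate (not isolated)
21 | spiro δ-lactone, carbonyl at C10 | O=C1CC[C@]2(CO1)[C@H](OCc1ccccc1)C[C@H](O[Si](C)(C)C(C)(C)C)C(C)(C)[C@@H]2CO[Si](C)(C)C(C)(C)C | intermediate
22 | C8 phenylselenide of 21 (C8 epimers) | O=C1C([Se]c3ccccc3)C[C@]2(CO1)[C@H](OCc1ccccc1)C[C@H](O[Si](C)(C)C(C)(C)C)C(C)(C)[C@@H]2CO[Si](C)(C)C(C)(C)C | intermediate (not isolated)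
23 | selenoxide of 22 | O=C1C([Se](=O)c3ccccc3)C[C@]2(CO1)[C@H](OCc1ccccc1)C[C@H](O[Si](C)(C)C(C)(C)C)C(C)(C)[C@@H]2CO[Si](C)(C)C(C)(C)C | intermediate (not isolated)
24 | C7=C8 unsaturated spiro lactone | O=C1C=C[C@]2(CO1)[C@H](OCc1ccccc1)C[C@H](O[Si](C)(C)C(C)(C)C)C(C)(C)[C@@H]2CO[Si](C)(C)C(C)(C)C | intermediate
25 | methyl (2S)-3-hydroxy-2-methylpropanoate | C[C@@H](CO)C(=O)OC | starting material
26 | methyl (2S)-3-(benzyloxy)-2-methylpropanoate | C[C@@H](COCc1ccccc1)C(=O)OC | intermediate
27 | (2S)-3-(benzyloxy)-N-methoxy-N,2-dimethylpropanamide | C[C@@H](COCc1ccccc1)C(=O)N(C)OC | intermediate (not isolated)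
28 | (3S)-4-(benzyloxy)-3-methylbutan-2-one | C[C@@H](COCc1ccccc1)C(C)=O | intermediate
29 | (3S)-4-(benzyloxy)-3-methylbut-1-en-2-yl trifluoromethanesulfonate | C=C(OS(=O)(=O)C(F)(F)F)[C@@H](C)COCc1ccccc1 | intermediate
30 | tributyl(1-ethoxyvinyl)stannane | CCCC[Sn](CCCC)(CCCC)C(=C)OCC | starting material
31 | ({[(2R)-4-ethoxy-2-methyl-3-methylidenepent-4-en-1-yl]oxy}methyl)benzene | C=C(OCC)C(=C)[C@@H](C)COCc1ccccc1 | intermediate
32 | cycloadduct enol ether (C4=C5, OEt on C5) | C[C@@H](COCc1ccccc1)C1=C(OCC)C[C@@H]2[C@H](C1)C(=O)OC[C@]23[C@H](OCc1ccccc1)C[C@H](O[Si](C)(C)C(C)(C)C)C(C)(C)[C@@H]3CO[Si](C)(C)C(C)(C)C | intermediate (not isolated)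
33 | C5 ketone, cis C7/C8 junction, C4 side chain equatorial | C[C@@H](COCc1ccccc1)[C@@H]1C(=O)C[C@@H]2[C@H](C1)C(=O)OC[C@]23[C@H](OCc1ccccc1)C[C@H](O[Si](C)(C)C(C)(C)C)C(C)(C)[C@@H]3CO[Si](C)(C)C(C)(C)C | intermediate
34 | C5 tosylhydrazone of 33 | C[C@@H](COCc1ccccc1)[C@@H]1C(=NNS(=O)(=O)c4ccc(C)cc4)C[C@@H]2[C@H](C1)C(=O)OC[C@]23[C@H](OCc1ccccc1)C[C@H](O[Si](C)(C)C(C)(C)C)C(C)(C)[C@@H]3CO[Si](C)(C)C(C)(C)C | intermediate
35 | C5 tosylhydrazine (C5 epimers) | C[C@@H](COCc1ccccc1)[C@@H]1C(NNS(=O)(=O)c4ccc(C)cc4)C[C@@H]2[C@H](C1)C(=O)OC[C@]23[C@H](OCc1ccccc1)C[C@H](O[Si](C)(C)C(C)(C)C)C(C)(C)[C@@H]3CO[Si](C)(C)C(C)(C)C | intermediate (not isolated)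
36 | C5 methylene compound | C[C@@H](COCc1ccccc1)[C@@H]1CC[C@@H]2[C@H](C1)C(=O)OC[C@]23[C@H](OCc1ccccc1)C[C@H](O[Si](C)(C)C(C)(C)C)C(C)(C)[C@@H]3CO[Si](C)(C)C(C)(C)C | intermediate
37 | C16,C18-diol | C[C@@H](COCc1ccccc1)[C@@H]1CC[C@@H]2[C@H](C1)C(=O)OC[C@]23[C@H](OCc1ccccc1)C[C@H](O)C(C)(C)[C@@H]3CO | intermediate
38 | C18 tosylate of 37 | C[C@@H](COCc1ccccc1)[C@@H]1CC[C@@H]2[C@H](C1)C(=O)OC[C@]23[C@H](OCc1ccccc1)C[C@H](O)C(C)(C)[C@@H]3COS(=O)(=O)c1ccc(C)cc1 | intermediate (not isolated)
39 | oxa-bridged C3,C14-dibenzyl ether | C[C@@H](COCc1ccccc1)[C@@H]1CC[C@@H]2[C@H](C1)C(=O)OC[C@]21[C@H](OCc3ccccc3)C[C@@H]2OC[C@H]1C2(C)C | intermediate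
40 | C3,C14-diol | C[C@@H](CO)[C@@H]1CC[C@@H]2[C@H](C1)C(=O)OC[C@]21[C@H](O)C[C@@H]2OC[C@H]1C2(C)C | intermediate
41 | C14 ketone C3 aldehyde | C[C@@H](C=O)[C@@H]1CC[C@@H]2[C@H](C1)C(=O)OC[C@]21C(=O)C[C@@H]2OC[C@H]1C2(C)C | intermediate (not isolated)
42 | CNP0152427.1 | C[C@@H](C(=O)O)[C@@H]1CC[C@@H]2[C@H](C1)C(=O)OC[C@]21C(=O)C[C@@H]2OC[C@H]1C2(C)C | target

Total step count: 26. Longest linear sequence: 21 steps (steps 1, 2, 4–15 and 20–26, counted from 1); step 3 and steps 16–19 are side branches.

Steps most likely to fail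

Step 8. The ring closure may stall, because the attacking enol carbon is fully substituted and the alkyne carbon sits next to a quaternary center. The two faces of the enol may also be attacked with little preference: C16 is four atoms from C13, and axial and equatorial placement of its silyloxy group differ little in energy in a ring whose 1,3-positions carry no axial hydrogens. The fallback makes the ring first and the quaternary center second, under catalyst control. It sets out from 10: the same gold catalyst should cyclise this unsubstituted β-keto ester more easily to methyl (4S)-4-[(tert-butyldimethylsilyl)oxy]-3,3-dimethyl-2-methylidene-6-oxocyclohexane-1-carboxylate F1, kept under neutral conditions so that the methylidene does not move into conjugation. Michael addition of F1 to 11 under a chiral phase-transfer catalyst (N-(9-anthracenylmethyl)cinchonidinium bromide or its cinchoninium pseudo-enantiomer, whichever matches the substrate, Cs2CO3, toluene, −20 °C) then puts the propanoate arm on C13 and comes back to the route at 13.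

Step 20. Cycloaddition at C7 may not take place, because this β-carbon is neopentyl and flanked on both faces, and the Lewis acid may instead polymerise or hydrolyse the alkoxy diene. The fallback replaces the pericyclic step by its anionic counterpart. It sets out from 31: mild hydrolysis (oxalic acid, wet THF) gives (4R)-5-(benzyloxy)-4-methyl-3-methylidenepentan-2-one F2. Its kinetic lithium dienolate (LiN(iPr)2, THF, −78 °C) adds to 24 at C7, and the lactone enolate so formed closes onto the enone (Michael–Michael ring closure, −78 → 0 °C). Protonation gives the C5 ketone directly, so the fallback comes back at 33 with the same face preference and the same equilibration at C4.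

Step 4. The catalytic aldol may give low enantioselectivity or stop early, because the aldehyde carbonyl is flanked by a quaternary carbon. The fallback uses a stoichiometric chiral allylborane that tolerates such aldehydes. It sets out from 3: allylboration with (−)-Ipc2B(allyl) (from (+)-α-pinene; Et2O, −78 °C, then NaOH/H2O2) gives (4S)-5,5-dimethylhept-1-en-6-yn-4-ol F3. TBSOTf and 2,6-lutidine give its silyl ether tert-butyl{[(4S)-5,5-dimethylhept-1-en-6-yn-4-yl]oxy}dimethylsilane F4. OsO4 (cat.)/NaIO4 with 2,6-lutidine cleaves the alkene, leaving the alkyne, to (3S)-3-[(tert-butyldimethylsilyl)oxy]-4,4-dimethylhex-5-ynal F5. SnCl2-catalysed homologation of F5 with methyl diazoacetate (CH2Cl2, rt) gives the β-keto ester and comes back at 10, without steps 3, 5 and 6.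

Further compounds
F1 | step 8 | methyl (4S)-4-[(tert-butyldimethylsilyl)oxy]-3,3-dimethyl-2-methylidene-6-oxocyclohexane-1-carboxylate (C1 epimers and enol) | COC(=O)C1C(=O)C[C@H](O[Si](C)(C)C(C)(C)C)C(C)(C)C1=C
F2 | step 20 | (4R)-5-(benzyloxy)-4-methyl-3-methylidenepentan-2-one | CC(=O)C(=C)[C@@H](C)COCc1ccccc1
F3 | step 4 | (4S)-5,5-dimethylhept-1-en-6-yn-4-ol | C=CC[C@H](O)C(C)(C)C#C
F4 | step 4 | tert-butyl{[(4S)-5,5-dimethylhept-1-en-6-yn-4-yl]oxy}dimethylsilane | C=CC[C@H](O[Si](C)(C)C(C)(C)C)C(C)(C)C#C
F5 | step 4 | (3S)-3-[(tert-butyldimethylsilyl)oxy]-4,4-dimethylhex-5-ynal | O=CC[C@H](O[Si](C)(C)C(C)(C)C)C(C)(C)C#C
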